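**Strategy.** The butyrolactone fused to the nine-membered ring carries its ring oxygen on the β-carbon and its methyl-bearing carbon on the α-carbon of the ring ketone, so it is disconnected to an (E)-enone and (S)-2-bromopropanoic acid. One aminocatalytic cascade (oxygen conjugate addition of the carboxylate, then enamine alkylation) closes this lactone, sets three stereocentres and gives the target directly. The enone precursor, a bicyclic lactam with an (E)-cyclononene, arises by a tethered zwitterionic aza-Claisen ring expansion of a cis-2,5-disubstituted 2-alkenylpyrrolidine made from trans-4-hydroxy-L-proline, whose hydroxyl becomes the ketone.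

Key step: step 16

Remark on numbering: atoms are counted along the target SMILES (C1–C2 ethyl, C3, C4, O5, C6, C7, C8 methyl, C9, C10 ketone, C11, C12, C13–C17 with O18 second lactone, N19, C20–C23, C24, C25 lactam carbonyl).
Assumption: compounds 1, 6, 13, 19 and 27 are taken as commercial; amine and amino acid intermediates are drawn neutral although 18 and 21 are handled as salts or used at once.

Step 1
Reactants: 1 N-Boc-trans-4-hydroxy-L-proline methyl ester
Product: 2 triisopropylsilyl ether of 1
Conditions: TIPSOTf, 2,6-lutidine, CH2Cl2, 0 °C → rt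
Reagents that add atoms: triisopropylsilyl trifluoromethanesulfonate, CC(C)[Si](C(C)C)(C(C)C)OS(=O)(=O)C(F)(F)F
Why: Silyl ether protection of the secondary alcohol with a silyl triflate and a hindered base; no stereocentre is touched and the bulky group later steers the addition next to it.

Step 2
Reactants: 2 triisopropylsilyl ether of 1
Product: 3 (2S,4R)-5-oxo lactam
Conditions: RuO2·xH2O (cat.), NaIO4, EtOAc/H2O, rt
Reagents that add atoms: sodium periodate, [Na+].[O-]I(=O)(=O)=O
Why: Ruthenium tetroxide, formed catalytically from RuO2 and NaIO4, oxidizes the methylene next to the carbamate nitrogen to the lactam (RuO4 oxidation of N-acyl amines) without touching C2 or C4.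

Step 3
Reactants: 3 (2S,4R)-5-oxo lactam
Product: 5 (2S,4R)-5-methoxy N,O-acetal (C5 epimers), via hemiaminal 4 (not isolated)
Conditions: LiBEt3H, THF, −78 °C; then MeOH, PPTS (cat.), rt
Reagents that add atoms: methanol, CO
Why: The imide-like ring carbonyl of the N-Boc lactam is reduced chemoselectively over the methyl ester (partial lactam reduction) and the hemiaminal is exchanged to the N,O-acetal; the new centre is uncontrolled and is erased in step 5.

Step 4
Reactants: 6 but-1-yne
Product: 8 potassium (E)-but-1-en-1-yltrifluoroborate, via alkenyl catecholboronate 7 (not isolated)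
Conditions: catecholborane, neat, 70 °C (sealed tube); then KHF2, H2O/Et2O, rt
Reagents that add atoms: catecholborane, B1Oc2ccccc2O1; potassium hydrogen difluoride, [K+].F[H-]F
Why: syn-Hydroboration of the terminal alkyne places boron at the terminus with (E) geometry, and fluoride exchange gives the stable trifluoroborate (alkyne hydroboration).

Step 5
Reactants: 5 (2S,4R)-5-methoxy N,O-acetal; 8 potassium (E)-but-1-en-1-yltrifluoroborate
Product: 10 (2S,4R,5S)-5-[(E)-but-1-enyl] pyrrolidine diester, via N-acyliminium ion 9 (not isolated)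
Conditions: BF3·OEt2, CH2Cl2, −78 → 0 °C
Reagents that add atoms: none
Why: BF3 ionizes the N,O-acetal and the alkenyltrifluoroborate transfers the butenyl group to the N-acyliminium ion anti to the adjacent bulky silyloxy group, which should give the 4,5-trans and hence 2,5-cis product with the (E) geometry retained (N-acyliminium alkenylation).

Step 6
Reactants: 10 (2S,4R,5S)-5-[(E)-but-1-enyl] pyrrolidine diester
Product: 11 pyrrolidine-2-carboxylic acid
Conditions: LiOH, THF/H2O, 0 °C; then 1 M HCl to pH 3
Reagents that add atoms: lithium hydroxide, [Li+].[OH-]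
Why: Saponification of the methyl ester under conditions that leave the carbamate, the silyl ether and the α-stereocentre intact.

Step 7
Reactants: 11 pyrrolidine-2-carboxylic acid
Product: 12 S-ethyl thioester
Conditions: EtSH, EDC·HCl, DMAP (cat.), CH2Cl2, 0 °C → rt
Reagents that add atoms: ethanethiol, CCS
Why: Carbodiimide-mediated (Steglich-type) thioesterification provides the acyl donor for ketone synthesis without epimerization.

Step 8
Reactants: 12 S-ethyl thioester; 13 methyl (R)-3-bromo-2-methylpropanoate
Product: 15 γ-keto ester, via alkylzinc bromide 14 (not isolated)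
Conditions: 13, Zn dust, I2 (cat.), DMA, 70 °C; then 12, PdCl2(PPh3)2 (5 mol%), toluene, rt
Reagents that add atoms: none
Why: Zinc inserts into the primary C–Br bond and the alkylzinc couples with the thioester under palladium catalysis (Fukuyama ketone synthesis) without over-addition; the methyl-bearing centre C15 comes unchanged from 13.

Step 9
Reactants: 15 γ-keto ester
Product: 17 N-Boc pyrrolidinyl lactone, via hydroxy ester 16 (not isolated)
Conditions: LiBH(s-Bu)3, THF, −78 °C; AcOH; then PPTS, toluene, 60 °C
Reagents that add atoms: none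
Why: The bulky hydride should attack in the Felkin–Anh mode with the carbamate nitrogen anti to the incoming hydride, giving the syn (threo) amino alcohol with (S) configuration at C13, and acid then closes the γ-lactone (Felkin–Anh reduction then lactonization).

Step 10
Reactants: 17 N-Boc pyrrolidinyl lactone
Product: 18 secondary amine
Conditions: TFA, CH2Cl2, 0 °C; then cold aq. NaHCO3, used at once
Reagents that add atoms: none
Why: Acidolysis of the tert-butyl carbamate, which the triisopropylsilyl ether and the lactone survive; immediate use keeps the free amine from attacking the lactone.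

Step 11
Reactants: 18 secondary amine; 19 methyl 6-oxohexanoate
Product: 20 tertiary amine methyl ester
Conditions: NaBH(OAc)3, AcOH (1 equiv), ClCH2CH2Cl, rt
Reagents that add atoms: none
Why: Reductive amination alkylates the hindered cis-2,5-disubstituted pyrrolidine under mildly acidic conditions in which the lactone is not attacked.

Step 12
Reactants: 20 tertiary amine methyl ester
Product: 21 amino acid
Conditions: LiOH, THF/H2O, 0 °C → rt; then 1 M HCl to pH 3
Reagents that add atoms: lithium hydroxide, [Li+].[OH-]
Why: Saponification frees the chain carboxylic acid; the γ-lactone opens reversibly and recloses on acidification (γ-hydroxy acid lactonization), and no stereocentre is enolizable under these conditions.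

Step 13
Reactants: 21 amino acid
Product: 24 ring-expanded bicyclic (E)-alkene lactam, via acyl fluoride 22 (not isolated), via acylammonium enolate 23 (not isolated)
Conditions: cyanuric fluoride, pyridine, CH2Cl2, −20 → 0 °C; then K2CO3, CHCl3 (0.005 M), 0 → 45 °C
Reagents that add atoms: none
Why: Proposed new method: the acid fluoride acylates the tertiary amine intramolecularly on the face anti to both ring substituents, deprotonation gives a spiro acylammonium enolate, and this zwitterion undergoes a [3,3] shift that breaks N19–C9 and forms C24–C3; the closest known reaction is the zwitterionic (ketene) aza-Claisen ring expansion of N-alkyl-2-vinylpyrrolidines with external acyl halides, here with the acyl group tethered to nitrogen. A chair transition state with the ring-fixed enolate geometry, the ethyl group equatorial and the pyrrolidine C9–C10 bond equatorial should set C3 and C24, give the (E)-alkene and leave its outer face exposed.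

Step 14
Reactants: 24 ring-expanded bicyclic (E)-alkene lactam
Product: 25 allylic alcohol
Conditions: Bu4NF, AcOH, THF, 0 °C → rt
Reagents that add atoms: none
Why: Fluoride-mediated desilylation, buffered with acetic acid so that the lactone and lactam stay intact.

Step 15
Reactants: 25 allylic alcohol
Product: 26 (E)-enone
Conditions: Dess–Martin periodinane, CH2Cl2, 0 °C → rt
Reagents that add atoms: none
Why: Dess–Martin oxidation of the allylic alcohol under near-neutral conditions should give the enone without isomerizing the (E)-alkene or the adjacent stereocentres.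

Step 16
Reactants: 26 (E)-enone; 27 (S)-2-bromopropanoic acid
Product: 31 target, via iminium 2-bromopropanoate 28 (not isolated), via acyloxy enamine 29 (not isolated), via lactone iminium bromide 30 (not isolated)
Conditions: 27 (2 equiv), Ph2CHNH2 (30 mol%), 2,6-lutidine (1.2 equiv), CHCl3, 30 °C
Reagents that add atoms: none
Why: Proposed new method: the primary amine converts the C10 ketone into an iminium ion whose 2-bromopropanoate counter-ion adds through oxygen to the β-carbon C4, and the neutral enamine so formed alkylates at C9 with the α-bromo ester carbon C7 before hydrolysis returns the ketone and the amine; a bare carboxylate would not add to the enone, but as an iminium-to-enamine step the addition creates no charge. The closest known reaction types are aminocatalytic Michael-initiated ring closures of enones (cyclopropanation with bromomalonates, epoxidation with peroxides) and the Stork enamine alkylation with α-halo esters. The lactone closes by a 5-exo-tet displacement at C7. C7 is set by inversion of the (S)-bromide, C4 by attack of the carboxylate on the exposed outer face of the (E)-enone (transannular lactam on the inner face, C3 ethyl pseudo-equatorial), and C9 by ring closure on that same face with allylic 1,3-strain in the enamine holding C3 and C10 anti, which should give the trans ring fusion. The step needs oxygen-to-β and carbon-to-α regiochemistry, fixed by the polarity of the enone, and chemoselectivity over the saturated lactone and the lactam, which offer no conjugate acceptor; the weakly basic buffer avoids β-elimination of the product.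

**Compound list**

1 | N-Boc-trans-4-hydroxy-L-proline methyl ester, 1-tert-butyl 2-methyl (2S,4R)-4-hydroxypyrrolidine-1,2-dicarboxylate | COC(=O)[C@@H]1C[C@@H](O)CN1C(=O)OC(C)(C)C | starting material
2 | 1-tert-butyl 2-methyl (2S,4R)-4-(triisopropylsilyloxy)pyrrolidine-1,2-dicarboxylate | COC(=O)[C@@H]1C[C@@H](O[Si](C(C)C)(C(C)C)C(C)C)CN1C(=O)OC(C)(C)C | intermediate
3 | 1-tert-butyl 2-methyl (2S,4R)-5-oxo-4-(triisopropylsilyloxy)pyrrolidine-1,2-dicarboxylate | COC(=O)[C@@H]1C[C@@H](O[Si](C(C)C)(C(C)C)C(C)C)C(=O)N1C(=O)OC(C)(C)C | intermediate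
4 | (2S,4R)-5-hydroxy hemiaminal of 3 (C5 epimers) | COC(=O)[C@@H]1C[C@@H](O[Si](C(C)C)(C(C)C)C(C)C)C(O)N1C(=O)OC(C)(C)C | intermediate
5 | 1-tert-butyl 2-methyl (2S,4R)-5-methoxy-4-(triisopropylsilyloxy)pyrrolidine-1,2-dicarboxylate (C5 epimers) | COC(=O)[C@@H]1C[C@@H](O[Si](C(C)C)(C(C)C)C(C)C)C(OC)N1C(=O)OC(C)(C)C | intermediate
6 | but-1-yne | CCC#C | starting material
7 | (E)-2-(but-1-en-1-yl)-1,3,2-benzodioxaborole | CC/C=C/B1Oc2ccccc2O1 | intermediate
8 | potassium (E)-but-1-en-1-yltrifluoroborate | CC/C=C/[B-](F)(F)F.[K+] | intermediate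
9 | N-acyliminium ion from 5, methoxytrifluoroborate salt | COC(=O)[C@@H]1C[C@@H](O[Si](C(C)C)(C(C)C)C(C)C)C=[N+]1C(=O)OC(C)(C)C.CO[B-](F)(F)F | intermediate
10 | 1-tert-butyl 2-methyl (2S,4R,5S)-5-[(E)-but-1-en-1-yl]-4-(triisopropylsilyloxy)pyrrolidine-1,2-dicarboxylate | COC(=O)[C@@H]1C[C@@H](O[Si](C(C)C)(C(C)C)C(C)C)[C@H](/C=C/CC)N1C(=O)OC(C)(C)C | intermediate
11 | (2S,4R,5S)-1-Boc-5-[(E)-but-1-enyl]-4-(triisopropylsilyloxy)pyrrolidine-2-carboxylic acid | OC(=O)[C@@H]1C[C@@H](O[Si](C(C)C)(C(C)C)C(C)C)[C@H](/C=C/CC)N1C(=O)OC(C)(C)C | intermediate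
12 | S-ethyl thioester of 11 | CCSC(=O)[C@@H]1C[C@@H](O[Si](C(C)C)(C(C)C)C(C)C)[C@H](/C=C/CC)N1C(=O)OC(C)(C)C | intermediate
13 | methyl (R)-3-bromo-2-methylpropanoate | COC(=O)[C@@H](C)CBr | starting material
14 | [(2R)-3-methoxy-2-methyl-3-oxopropyl]zinc bromide | COC(=O)[C@@H](C)C[Zn]Br | intermediate
15 | tert-butyl (2S,3R,5S)-2-[(E)-but-1-enyl]-5-[(3S)-4-methoxy-3-methyl-4-oxobutanoyl]-3-(triisopropylsilyloxy)pyrrolidine-1-carboxylate | COC(=O)[C@@H](C)CC(=O)[C@@H]1C[C@@H](O[Si](C(C)C)(C(C)C)C(C)C)[C@H](/C=C/CC)N1C(=O)OC(C)(C)C | intermediate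
16 | tert-butyl (2S,3R,5S)-2-[(E)-but-1-enyl]-5-[(1S,3S)-1-hydroxy-4-methoxy-3-methyl-4-oxobutyl]-3-(triisopropylsilyloxy)pyrrolidine-1-carboxylate | COC(=O)[C@@H](C)C[C@H](O)[C@@H]1C[C@@H](O[Si](C(C)C)(C(C)C)C(C)C)[C@H](/C=C/CC)N1C(=O)OC(C)(C)C | intermediate
17 | tert-butyl (2S,3R,5S)-2-[(E)-but-1-enyl]-5-[(2S,4S)-4-methyl-5-oxooxolan-2-yl]-3-(triisopropylsilyloxy)pyrrolidine-1-carboxylate | O=C1O[C@@H](C[C@@H]1C)[C@@H]2C[C@@H](O[Si](C(C)C)(C(C)C)C(C)C)[C@H](/C=C/CC)N2C(=O)OC(C)(C)C | intermediate
18 | (3S,5S)-5-[(2S,4R,5S)-5-[(E)-but-1-enyl]-4-(triisopropylsilyloxy)pyrrolidin-2-yl]-3-methyloxolan-2-one | O=C1O[C@@H](C[C@@H]1C)[C@@H]2C[C@@H](O[Si](C(C)C)(C(C)C)C(C)C)[C@H](/C=C/CC)N2 | intermediate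
19 | methyl 6-oxohexanoate | COC(=O)CCCCC=O | starting material
20 | methyl 6-[(2S,3R,5S)-2-[(E)-but-1-enyl]-5-[(2S,4S)-4-methyl-5-oxooxolan-2-yl]-3-(triisopropylsilyloxy)pyrrolidin-1-yl]hexanoate | O=C1O[C@@H](C[C@@H]1C)[C@@H]2C[C@@H](O[Si](C(C)C)(C(C)C)C(C)C)[C@H](/C=C/CC)N2CCCCCC(=O)OC | intermediate
21 | 6-[pyrrolidin-1-yl]hexanoic acid corresponding to 20 | O=C1O[C@@H](C[C@@H]1C)[C@@H]2C[C@@H](O[Si](C(C)C)(C(C)C)C(C)C)[C@H](/C=C/CC)N2CCCCCC(=O)O | intermediate
22 | acyl fluoride of 21 | O=C1O[C@@H](C[C@@H]1C)[C@@H]2C[C@@H](O[Si](C(C)C)(C(C)C)C(C)C)[C@H](/C=C/CC)N2CCCCCC(=O)F | intermediate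
23 | spiro acylammonium enolate (zwitterion; seven-membered ketene N,O-acetal ring spiro-fused at nitrogen to the pyrrolidine) | O=C1O[C@@H](C[C@@H]1C)[C@@H]2C[C@@H](O[Si](C(C)C)(C(C)C)C(C)C)[C@H](/C=C/CC)[N+]23CCCCC=C3[O-] | intermediate
24 | 1-azabicyclo[6.4.1]tridec-5-en-13-one with (E)-C4=C9, 7-ethyl, 4-(triisopropylsilyloxy) and 2-[(2S,4S)-4-methyl-5-oxooxolan-2-yl] groups (configuration as in the SMILES) | CC[C@H]1/C=C/[C@H](O[Si](C(C)C)(C(C)C)C(C)C)C[C@@H]([C@@H]2C[C@H](C)C(=O)O2)N2CCCC[C@@H]1C2=O | intermediate
25 | allylic alcohol from 24 (C10 hydroxyl) | CC[C@H]1/C=C/[C@H](O)C[C@@H]([C@@H]2C[C@H](C)C(=O)O2)N2CCCC[C@@H]1C2=O | intermediate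
26 | (E)-enone (C4=C9–C10=O) of the bicyclic lactam | CC[C@H]1/C=C/C(=O)C[C@@H]([C@@H]2C[C@H](C)C(=O)O2)N2CCCC[C@@H]1C2=O | intermediate
27 | (S)-2-bromopropanoic acid | C[C@H](Br)C(=O)O | starting material
28 | N-benzhydryl iminium ion of 26 with (S)-2-bromopropanoate counter-ion | CC[C@H]1/C=C/C(=[NH+]C(c3ccccc3)c3ccccc3)C[C@@H]([C@@H]2C[C@H](C)C(=O)O2)N2CCCC[C@@H]1C2=O.C[C@H](Br)C(=O)[O-] | intermediate
29 | C4 (S)-2-bromopropanoyloxy enamine (C9=C10–NH–CHPh2) | CC[C@H]1[C@H](OC(=O)[C@H](C)Br)C=C(NC(c3ccccc3)c3ccccc3)C[C@@H]([C@@H]2C[C@H](C)C(=O)O2)N2CCCC[C@@H]1C2=O | intermediate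
30 | N-benzhydryl iminium bromide of the target | CC[C@H]1[C@@H]2OC(=O)[C@@H](C)[C@H]2C(=[NH+]C(c3ccccc3)c3ccccc3)C[C@@H]([C@@H]2C[C@H](C)C(=O)O2)N2CCCC[C@@H]1C2=O.[Br-] | intermediate
31 | target | CC[C@H]1[C@@H]2OC(=O)[C@@H](C)[C@H]2C(=O)C[C@@H]([C@@H]2C[C@H](C)C(=O)O2)N2CCCC[C@@H]1C2=O | target

**Step count.** 16 steps in total; the longest linear sequence is 15 steps (steps 1–3 and 5–16 from compound 1), with step 4 as a one-step side branch.

**Steps most likely to fail**

Step 16 (key step, new method). The reversible conjugate addition may not be followed fast enough by the enamine alkylation. The enone could then isomerize from (E) to (Z) or deconjugate through a dienamine (loss of C3), the bromide set free could exchange at C7 and erode its configuration, or the product could reopen by β-elimination. The fallback sets out from 24 and returns at 31, and forms the same two bonds in one operation by known radical–polar chemistry. Oxidative lactone annulation of the (E)-alkene with 2-methylmalonic acid and Mn(OAc)3·2H2O in AcOH at 70 °C should add the malonyl radical to C9 (the developing cation at C4 is remote from the silyloxy group) and close the lactone on C4, giving the carboxy lactone F1. Thermal decarboxylation in DMSO at 120 °C, with kinetic reprotonation of the lactone enolate (LiN(i-Pr)2, then a hindered phenol) if C7 needs correction, gives the methyl lactone silyl ether F2. Bu4NF then gives the hydroxy lactone F3, and Dess–Martin oxidation gives 31.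

Step 13 (new method). Intermolecular acylation and oligomerization may outrun the formation of the spiro acylammonium ion, fluoride or carboxylate may open the allylic C–N bond, or a boat transition state may deliver the C3 epimer. The fallback sets out from 18 and returns at 24 and uses the established intermolecular ring expansion. Reductive amination with 4-methoxybenzaldehyde (NaBH(OAc)3) gives the N-(4-methoxybenzyl) amine F4. Zwitterionic aza-Claisen rearrangement with 6-bromohexanoyl fluoride (Me3Al, K2CO3, CHCl3) gives the nine-membered N-(4-methoxybenzyl) lactam F5, expected as the C24 epimer because the open-chain enolate has the opposite geometry. (NH4)2Ce(NO3)6 removes the benzyl group to give the secondary lactam F6, and NaH in THF at high dilution closes the seven-membered ring by N-alkylation to give the C24-epimeric bicyclic lactam F7. Enolization at the C24 bridgehead (KOt-Bu, t-BuOH) and reprotonation should then give 24.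

Step 9. Facial selectivity of hydride delivery may be poor if a chelated transition state competes with the Felkin–Anh one, and the alkoxide may attack the carbamate instead of the ester. The fallback sets out from 15 and returns at 17. Chelation-controlled reduction with Zn(BH4)2 at −78 °C gives the anti hydroxy ester F8, kept from lactonizing by a neutral work-up. Mitsunobu inversion with 4-nitrobenzoic acid (PPh3, diisopropyl azodicarboxylate) gives the inverted 4-nitrobenzoate F9, and K2CO3 in MeOH cleaves the benzoate and lets the (S)-alkoxide close the lactone 17.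

Further compounds
F1 | step 16 | C7 carboxy lactone silyl ether (C7 epimers) | CC[C@H]1[C@@H]2OC(=O)C(C)(C(=O)O)[C@H]2[C@H](O[Si](C(C)C)(C(C)C)C(C)C)C[C@@H]([C@@H]2C[C@H](C)C(=O)O2)N2CCCC[C@@H]1C2=O
F2 | step 16 | target skeleton with C10 triisopropylsilyloxy in place of the ketone | CC[C@H]1[C@@H]2OC(=O)[C@@H](C)[C@H]2[C@H](O[Si](C(C)C)(C(C)C)C(C)C)C[C@@H]([C@@H]2C[C@H](C)C(=O)O2)N2CCCC[C@@H]1C2=O
F3 | step 16 | C10 alcohol of the target | CC[C@H]1[C@@H]2OC(=O)[C@@H](C)[C@H]2[C@H](O)C[C@@H]([C@@H]2C[C@H](C)C(=O)O2)N2CCCC[C@@H]1C2=O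
F4 | step 13 | N-(4-methoxybenzyl) derivative of 18 | O=C1O[C@@H](C[C@@H]1C)[C@@H]2C[C@@H](O[Si](C(C)C)(C(C)C)C(C)C)[C@H](/C=C/CC)N2Cc1ccc(OC)cc1
F5 | step 13 | nine-membered (E)-alkene N-(4-methoxybenzyl) lactam with 4-bromobutyl at C24 (C24 epimer) | CC[C@H]1/C=C/[C@H](O[Si](C(C)C)(C(C)C)C(C)C)C[C@@H]([C@@H]2C[C@H](C)C(=O)O2)N(Cc2ccc(OC)cc2)C(=O)[C@@H]1CCCCBr
F6 | step 13 | nine-membered (E)-alkene secondary lactam with 4-bromobutyl at C24 | CC[C@H]1/C=C/[C@H](O[Si](C(C)C)(C(C)C)C(C)C)C[C@@H]([C@@H]2C[C@H](C)C(=O)O2)NC(=O)[C@@H]1CCCCBr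
F7 | step 13 | C24 epimer of 24 | CC[C@H]1/C=C/[C@H](O[Si](C(C)C)(C(C)C)C(C)C)C[C@@H]([C@@H]2C[C@H](C)C(=O)O2)N2CCCC[C@H]1C2=O
F8 | step 9 | C13 epimer of 16 (anti hydroxy ester) | COC(=O)[C@@H](C)C[C@@H](O)[C@@H]1C[C@@H](O[Si](C(C)C)(C(C)C)C(C)C)[C@H](/C=C/CC)N1C(=O)OC(C)(C)C
F9 | step 9 | 4-nitrobenzoate of 16 | COC(=O)[C@@H](C)C[C@H](OC(=O)c2ccc(cc2)[N+](=O)[O-])[C@@H]1C[C@@H](O[Si](C(C)C)(C(C)C)C(C)C)[C@H](/C=C/CC)N1C(=O)OC(C)(C)C
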